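**Retrosynthetic overview**

- The target is a 2',4',2-trihydroxychalcone whose ring A carries an (S)-lavandulyl chain at C3'. Rings A and B are bought and no ring is formed.
- The strategy rests on the stereogenic CH of the side chain, which bears the isopropenyl group and a CH2 bonded to C3' of ring A (the ring carbon between the two phenolic oxygens).
- Key disconnection: the CH–isopropenyl bond and the C3'–CH2 bond are made together by enantioselective conjunctive coupling of an (isopropenyl)(vinyl)borate with the bis-MOM ether of 2-bromoresorcinol, giving a secondary allylic boronate.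
- Boron is then replaced with retention by the prenyl arm: one-carbon Matteson homologation, then B-alkyl Suzuki–Miyaura coupling with 1-bromo-2-methylpropene.
- The enone comes last: MOM-directed ortho-lithiation at C1', acylation with a MOM-protected 2-hydroxycinnamoyl Weinreb amide, then acidic removal of the three MOM groups.

Key step: step 2

Assumption: "MandyPhos" means 1,1'-bis[bis(4-methoxy-3,5-dimethylphenyl)phosphino]-2,2'-bis[α-(dimethylamino)benzyl]ferrocene. The (Rp,Rp) enantiomer is written in step 2; if oxidation of a sample of the boronate to the allylic alcohol shows the (R) series, the commercial (Sp,Sp) antipode is used in the same step.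

**Route**

Step 1
Reactants: 1 2-bromoresorcinol
Product: 2 2-bromo-1,3-bis(methoxymethoxy)benzene
Conditions: NaH, MOMCl, DMF, 0 °C to rt
Reagents that add atoms: chloromethyl methyl ether (MOMCl), COCCl
Why: Williamson-type O-alkylation of both phenoxides gives the bis-MOM ether, which tolerates the organometallic steps and later serves as the ortho-directing group.

Step 2
Reactants: 2 2-bromo-1,3-bis(methoxymethoxy)benzene; 3 isopropenylboronic acid pinacol ester; 4 vinylmagnesium bromide
Product: 6 (S)-allylic boronate 2-[(2S)-1-[2,6-bis(methoxymethoxy)phenyl]-3-methylbut-3-en-2-yl]-4,4,5,5-tetramethyl-1,3,2-dioxaborolane, via bis(alkenyl)borate 5 (not isolated)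
Conditions: 3 + 4, THF, 0 °C to rt; then NaOTf, Pd(OAc)2 (cat.), (Rp,Rp)-MandyPhos (cat.), 2, THF/DMSO, 40–60 °C
Reagents that add atoms: none
Why: Oxidative addition of the carbon–bromine bond of 2 to zerovalent palladium carrying the chiral bisphosphine gives an arylpalladium species (NaOTf acting as halide scavenger) that binds the unsubstituted vinyl group of borate 5; this triggers an anti 1,2-metallate shift of the isopropenyl group from boron to the boron-bound vinyl carbon, which becomes the stereocenter, and reductive elimination from the divalent alkylpalladium joins the former vinyl terminus to the ring carbon between the two MOM ethers. The closest known reaction type is the palladium-catalysed enantioselective conjunctive cross-coupling of Grignard-derived bis(alkenyl)borates with aryl halides or triflates, which gives secondary allylic pinacol boronates. No ring is closed. The new stereocenter is set by catalyst control, the ferrocenyl ligand deciding which face of the bound vinyl group receives the migrating isopropenyl group. The step needs site selectivity between the two alkenes and conjunctive coupling in preference to direct Suzuki–Miyaura transfer of an alkenyl group; the first is secured by the steric difference between the vinyl and the 1,1-disubstituted isopropenyl group, the second by the chelating bisphosphine, which leaves no open site for transmetalation. The two ortho MOM ethers are expected to slow oxidative addition, so the step is run warm with a slight excess of the borate.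

Step 3
Reactants: 6 (S)-allylic boronate
Product: 8 2-[(2S)-2-[2,6-bis(methoxymethoxy)benzyl]-3-methylbut-3-en-1-yl]-4,4,5,5-tetramethyl-1,3,2-dioxaborolane, via chloromethyl boronate complex 7 (not isolated)
Conditions: BrCH2Cl, n-BuLi, THF, −78 °C to rt
Reagents that add atoms: bromochloromethane, ClCBr
Why: Matteson homologation, in which chloromethyllithium formed in situ adds to boron and the secondary allylic carbon migrates 1,2 with loss of chloride and retention of configuration, so the stereocenter is carried over unchanged.

Step 4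
Reactants: 8 primary boronate; 9 1-bromo-2-methylprop-1-ene
Product: 10 2-[(2S)-5-methyl-2-(prop-1-en-2-yl)hex-4-en-1-yl]-1,3-bis(methoxymethoxy)benzene
Conditions: Pd(OAc)2 (cat.), RuPhos (2-dicyclohexylphosphino-2',6'-diisopropoxybiphenyl, cat.), KOH, THF/H2O, 70 °C
Reagents that add atoms: none
Why: B-alkyl Suzuki–Miyaura coupling of a hydroxide-activated primary alkyl pinacol boronate with an alkenyl bromide, the bulky biarylphosphine favouring reductive elimination over β-hydride elimination; the stereocenter is β to boron and is not a reacting centre.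

Step 5
Reactants: 11 salicylaldehyde
Product: 12 2-(methoxymethoxy)benzaldehyde
Conditions: NaH, MOMCl, DMF, 0 °C to rt
Reagents that add atoms: chloromethyl methyl ether (MOMCl), COCCl
Why: Williamson-type O-alkylation of the phenoxide masks the ring B hydroxyl as the same acetal used on ring A, so that one final operation frees all three phenols.

Step 6
Reactants: 12 2-(methoxymethoxy)benzaldehyde; 13 diethyl [2-(methoxy(methyl)amino)-2-oxoethyl]phosphonate
Product: 14 (E)-N-methoxy-N-methyl-3-[2-(methoxymethoxy)phenyl]prop-2-enamide
Conditions: NaH, THF, 0 °C to rt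
Reagents that add atoms: none
Why: Horner–Wadsworth–Emmons olefination with the stabilised amide phosphonate gives the (E)-alkene selectively and installs the Weinreb amide in the same operation.

Step 7
Reactants: 10 lavandulyl arene; 14 cinnamoyl Weinreb amide
Product: 17 (E)-1-[2,4-bis(methoxymethoxy)-3-[(2S)-5-methyl-2-(prop-1-en-2-yl)hex-4-en-1-yl]phenyl]-3-[2-(methoxymethoxy)phenyl]prop-2-en-1-one, via aryllithium 15 (not isolated), via lithium hemiaminal 16 (not isolated)
Conditions: n-BuLi, TMEDA, THF, −20 to 0 °C; then 14, −78 to 0 °C; aq. NH4Cl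
Reagents that add atoms: none
Why: Directed ortho-metalation by a MOM ether (the position between the two MOM ethers is blocked by the side chain) followed by Weinreb ketone synthesis, in which the chelated adduct 16 prevents over-addition and releases the enone only on work-up; the remote stereocenter carries no hydrogen acidic enough to be affected.

Step 8
Reactants: 17 tris-MOM chalcone
Product: 18 (E)-1-[2,4-dihydroxy-3-[(2S)-5-methyl-2-(prop-1-en-2-yl)hex-4-en-1-yl]phenyl]-3-(2-hydroxyphenyl)prop-2-en-1-one
Conditions: 3 M aq. HCl, MeOH, rt to 40 °C, dark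
Reagents that add atoms: none
Why: Acid-catalysed transacetalisation of the three aryl MOM ethers in methanol, run mild and without light to avoid phenol–alkene cyclisation to chromans and isomerisation or cyclisation of the 2-hydroxychalcone.

**Compound list**

1 | 2-bromoresorcinol | Oc1cccc(O)c1Br | starting material
2 | 2-bromo-1,3-bis(methoxymethoxy)benzene | COCOc1cccc(OCOC)c1Br | intermediate
3 | isopropenylboronic acid pinacol ester | C=C(C)B1OC(C)(C)C(C)(C)O1 | starting material
4 | vinylmagnesium bromide | C=C[Mg]Br | starting material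
5 | bromomagnesium ethenyl(prop-1-en-2-yl)(pinacolato)borate | C=C[B-]1(C(C)=C)OC(C)(C)C(C)(C)O1.[Mg+]Br | intermediate
6 | 2-[(2S)-1-[2,6-bis(methoxymethoxy)phenyl]-3-methylbut-3-en-2-yl]-4,4,5,5-tetramethyl-1,3,2-dioxaborolane | C=C(C)[C@@H](B1OC(C)(C)C(C)(C)O1)Cc1c(OCOC)cccc1OCOC | intermediate
7 | lithium (chloromethyl) boronate complex of 6 | C=C(C)[C@@H]([B-]1(CCl)OC(C)(C)C(C)(C)O1)Cc1c(OCOC)cccc1OCOC.[Li+] | intermediate
8 | 2-[(2S)-2-[2,6-bis(methoxymethoxy)benzyl]-3-methylbut-3-en-1-yl]-4,4,5,5-tetramethyl-1,3,2-dioxaborolane | C=C(C)[C@@H](CB1OC(C)(C)C(C)(C)O1)Cc1c(OCOC)cccc1OCOC | intermediate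
9 | 1-bromo-2-methylprop-1-ene | CC(C)=CBr | starting material
10 | 2-[(2S)-5-methyl-2-(prop-1-en-2-yl)hex-4-en-1-yl]-1,3-bis(methoxymethoxy)benzene | C=C(C)[C@@H](CC=C(C)C)Cc1c(OCOC)cccc1OCOC | intermediate
11 | salicylaldehyde | O=Cc1ccccc1O | starting material
12 | 2-(methoxymethoxy)benzaldehyde | COCOc1ccccc1C=O | intermediate
13 | diethyl [2-(methoxy(methyl)amino)-2-oxoethyl]phosphonate | CCOP(=O)(CC(=O)N(C)OC)OCC | starting material
14 | (E)-N-methoxy-N-methyl-3-[2-(methoxymethoxy)phenyl]prop-2-enamide | CON(C)C(=O)/C=C/c1ccccc1OCOC | intermediate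
15 | [2,4-bis(methoxymethoxy)-3-[(2S)-5-methyl-2-(prop-1-en-2-yl)hex-4-en-1-yl]phenyl]lithium | C=C(C)[C@@H](CC=C(C)C)Cc1c(OCOC)ccc([Li])c1OCOC | intermediate
16 | lithium alkoxide of the N-methoxy-N-methyl hemiaminal from 15 and 14 (mixture at the new carbon) | C=C(C)[C@@H](CC=C(C)C)Cc1c(OCOC)ccc(C(O[Li])(/C=C/c2ccccc2OCOC)N(C)OC)c1OCOC | intermediate
17 | (E)-1-[2,4-bis(methoxymethoxy)-3-[(2S)-5-methyl-2-(prop-1-en-2-yl)hex-4-en-1-yl]phenyl]-3-[2-(methoxymethoxy)phenyl]prop-2-en-1-one | C=C(C)[C@@H](CC=C(C)C)Cc1c(OCOC)ccc(C(=O)/C=C/c2ccccc2OCOC)c1OCOC | intermediate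
18 | (E)-1-[2,4-dihydroxy-3-[(2S)-5-methyl-2-(prop-1-en-2-yl)hex-4-en-1-yl]phenyl]-3-(2-hydroxyphenyl)prop-2-en-1-one | C=C(C)[C@@H](CC=C(C)C)Cc1c(O)ccc(C(=O)/C=C/c2ccccc2O)c1O | target

**Count**

Total steps: 8. Longest linear sequence: 6 (steps 1, 2, 3, 4, 7, 8); steps 5 and 6 form the side branch to 14.

**Steps most likely to fail**

1. Step 2. Oxidative addition of the electron-rich, doubly ortho-substituted bromide may be slow, so that direct alkenyl transfer, protodeboronation of the borate or a drop in enantioselectivity take over. The fallback is a lithiation–borylation that sets out from 2 and comes back at 6. Bromine–lithium exchange of 2 (n-BuLi, THF, −78 °C) gives [2,6-bis(methoxymethoxy)phenyl]lithium F1, which opens ethylene oxide to 2-[2,6-bis(methoxymethoxy)phenyl]ethanol F2. Carbamoylation (N,N-diisopropylcarbamoyl chloride, NaH, THF) gives 2-[2,6-bis(methoxymethoxy)phenyl]ethyl N,N-diisopropylcarbamate F3. Deprotonation with s-BuLi and (+)-sparteine (Et2O, −78 °C) should remove the pro-R hydrogen next to oxygen and give the (R)-configured lithiated carbamate F4. Trapping with 3 should give, with retention, the lithium boronate complex F5. Migration of the isopropenyl group with inversion at carbon (MgBr2·OEt2, warming) expels the carbamate and should give (S)-6.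

2. Step 7. The aryllithium may attack the β-carbon or the N-methoxy group of 14 instead of the carbonyl, or acylation may be incomplete. The fallback builds the enone by condensation; it sets out from 10 through aryllithium 15 and comes back at 17. Quenching 15 with N-methoxy-N-methylacetamide gives the lithium hemiaminal F6, which on work-up releases 1-[2,4-bis(methoxymethoxy)-3-[(2S)-5-methyl-2-(prop-1-en-2-yl)hex-4-en-1-yl]phenyl]ethan-1-one F7. Claisen–Schmidt condensation of this methyl ketone with 12 (KOH, EtOH, rt) passes through the aldol adduct F8 and dehydrates to 17; the stereocenter is not α to the carbonyl and is not at risk.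

3. Step 4. Transmetalation of the unactivated primary alkyl boronate may be slow, leaving room for protodeboronation and for β-hydride elimination and reinsertion at the alkylpalladium stage, which would move the double bond or erode the adjacent stereocenter. The fallback is a transition-metal-free Zweifel olefination that sets out from 8 and comes back at 10. Treatment of 9 with t-BuLi (2 equiv, THF, −78 °C) gives (2-methylprop-1-en-1-yl)lithium F9, which adds to 8 to give the lithium alkenyl boronate complex F10. Iodine (THF/MeOH, −78 °C) triggers 1,2-migration of the primary alkyl group to the β-iodoalkyl boronate F11, and NaOMe induces anti elimination of boron and iodine to give 10.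

**Further compounds**

F1 | step 2 | [2,6-bis(methoxymethoxy)phenyl]lithium | COCOc1cccc(OCOC)c1[Li]
F2 | step 2 | 2-[2,6-bis(methoxymethoxy)phenyl]ethanol | OCCc1c(OCOC)cccc1OCOC
F3 | step 2 | 2-[2,6-bis(methoxymethoxy)phenyl]ethyl N,N-diisopropylcarbamate | CC(C)N(C(C)C)C(=O)OCCc1c(OCOC)cccc1OCOC
F4 | step 2 | (R)-1-lithio-2-[2,6-bis(methoxymethoxy)phenyl]ethyl N,N-diisopropylcarbamate (sparteine complex, ligand not drawn) | [Li][C@@H](OC(=O)N(C(C)C)C(C)C)Cc1c(OCOC)cccc1OCOC
F5 | step 2 | lithium boronate complex of F4 with 3 | C=C(C)[B-]1(OC(C)(C)C(C)(C)O1)[C@@H](OC(=O)N(C(C)C)C(C)C)Cc1c(OCOC)cccc1OCOC.[Li+]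
F6 | step 7 | lithium alkoxide of the N-methoxy-N-methyl hemiaminal from 15 and N-methoxy-N-methylacetamide | C=C(C)[C@@H](CC=C(C)C)Cc1c(OCOC)ccc(C(C)(O[Li])N(C)OC)c1OCOC
F7 | step 7 | 1-[2,4-bis(methoxymethoxy)-3-[(2S)-5-methyl-2-(prop-1-en-2-yl)hex-4-en-1-yl]phenyl]ethan-1-one | C=C(C)[C@@H](CC=C(C)C)Cc1c(OCOC)ccc(C(C)=O)c1OCOC
F8 | step 7 | aldol adduct 1-[2,4-bis(methoxymethoxy)-3-[(2S)-5-methyl-2-(prop-1-en-2-yl)hex-4-en-1-yl]phenyl]-3-hydroxy-3-[2-(methoxymethoxy)phenyl]propan-1-one | C=C(C)[C@@H](CC=C(C)C)Cc1c(OCOC)ccc(C(=O)CC(O)c2ccccc2OCOC)c1OCOC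
F9 | step 4 | (2-methylprop-1-en-1-yl)lithium | CC(C)=C[Li]
F10 | step 4 | lithium (2-methylprop-1-en-1-yl) boronate complex of 8 | C=C(C)[C@@H](C[B-]1(C=C(C)C)OC(C)(C)C(C)(C)O1)Cc1c(OCOC)cccc1OCOC.[Li+]
F11 | step 4 | β-iodoalkyl boronate 2-[(4S)-4-[2,6-bis(methoxymethoxy)benzyl]-2-iodo-2,5-dimethylhex-5-en-3-yl]-4,4,5,5-tetramethyl-1,3,2-dioxaborolane (mixture at the boron-bearing carbon) | C=C(C)[C@@H](CC(B1OC(C)(C)C(C)(C)O1)C(C)(C)I)Cc1c(OCOC)cccc1OCOC
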